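**Retrosynthetic overview**
- The side chain is cut at the single bond between the vinyl CH (C4') and the next CH2 (C5'). This gives a C14 ring-bearing (E)-vinyl iodide and a C16 homofarnesyl borane made from (E,E)-farnesol, which are joined by a B-alkyl Suzuki-Miyaura coupling.
- The vinyl iodide goes back, through syn methylalumination of a terminal alkyne, to the C13 methyl ketone trans-4-(2-hydroxy-2,6,6-trimethylcyclohexyl)butan-2-one.
- The strategy rests on this feature: the ring CH carrying the chain and the neighbouring ring C(CH3)(OH) are trans beside the gem-dimethyl carbon, and the first olefinic chain carbon (C3', the one bearing CH3) stands 1,5 to the carbinol oxygen. A carbonyl at C3' can therefore bridge back to the carbinol carbon through a six-membered ring, so the hydroxy ketone is the hydrolysis product of a trans-fused dihydropyran.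
- Ring order: the cyclohexane and the temporary dihydropyran close in one cyclase step from (E)-geranylacetone; the dihydropyran is then opened by hydrolysis; no further ring is formed.

Key step: step 1

Assumption: geranylacetone is used as the isomerically pure 5E compound (the 5Z isomer would fold to the other relative configuration), and the cyclase is the recombinant enzyme from Alicyclobacillus acidocaldarius produced in Escherichia coli by standard expression.

Step 1
Reactants: 1 (E)-geranylacetone, (5E)-6,10-dimethylundeca-5,9-dien-2-one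
Product: 2 (4aS,8aS)-2,5,5,8a-tetramethyl-4a,5,6,7,8,8a-hexahydro-4H-chromene (trans-fused bicyclic enol ether)
Conditions: squalene-hopene cyclase from Alicyclobacillus acidocaldarius (recombinant, E. coli whole cells or detergent-solubilised membrane protein; wild type or an active-site variant selected for oxygen capture), citric acid/NaOH buffer pH 6.0, Triton X-100 (0.2%), 50 °C, 48–72 h; EtOAc extraction, Et3N-deactivated silica
Reagents that add atoms: none
Why: The catalytic aspartic acid of the cyclase protonates C9 of the terminal C9=C10 alkene of chair-folded 1, the C5=C6 alkene adds through C5 to the C10 cation, the ketone oxygen captures the resulting C6 cation, and the cyclic oxocarbenium ion loses a proton from C3 to leave the enol ether. The closest known reaction type is the enzymatic Brønsted-acid cation-olefin cyclisation with heteroatom termination that turns homofarnesol into ambroxide, and geranylacetone is an accepted substrate of this enzyme class. The cyclohexane closes in the 6-endo-trig mode (bond between the gem-dimethyl carbon and the future ring CH), and the dihydropyran closes by six-membered O–C bond formation onto the tertiary cation with the carbonyl carbon inside the new ring (endo with respect to C=O). C4a and C8a are set together: carbon and oxygen add anti across the E alkene in a chair fold, which gives the trans ring fusion, and the chiral active site, which binds one enantiomeric chair and protonates one alkene face, fixes the absolute sense as (4aS,8aS), the same as in ring A of hopene. The step needs enantiofacial selection and a stop after one carbocycle: the enzyme pocket supplies the first, while the E geometry, the lack of a third alkene and the 1,5 relation between the carbonyl oxygen and C6 supply the second. Material in which the oxocarbenium ion loses a methyl proton instead, or in which water intercepts the cation, converges on the same hydroxy ketone in step 2.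

Step 2
Reactants: 2 (4aS,8aS)-2,5,5,8a-tetramethyl-4a,5,6,7,8,8a-hexahydro-4H-chromene
Product: 3 4-[(1S,2S)-2-hydroxy-2,6,6-trimethylcyclohexyl]butan-2-one (trans hydroxy ketone)
Conditions: 0.5 M aq. HCl (0.2 equiv), THF/H2O 4:1, 0 °C → rt; NaHCO3 quench
Reagents that add atoms: water, O
Why: Acid-catalysed enol ether hydrolysis (protonation at C3, water addition at C2, opening of the hemiketal) cleaves only the O1–C2 bond, so the C8a–O bond and both stereocentres are untouched, and the large excess of water should hold the product as the open δ-hydroxy ketone.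

Step 3
Reactants: 3 4-[(1S,2S)-2-hydroxy-2,6,6-trimethylcyclohexyl]butan-2-one
Product: 4 4-[(1S,2S)-2,6,6-trimethyl-2-(triethylsilyloxy)cyclohexyl]butan-2-one
Conditions: TESOTf (1.3 equiv), 2,6-lutidine (2.5 equiv), CH2Cl2, −78 → −40 °C; aq. NaHCO3 quench
Reagents that add atoms: triethylsilyl trifluoromethanesulfonate, CC[Si](CC)(CC)OS(=O)(=O)C(F)(F)F
Why: Silyl ether formation with a silyl triflate and a hindered pyridine base is the standard way to cap a tertiary alcohol, and at low temperature O-silylation of the hydroxyl should outrun enol silylation of the ketone and acid-driven reclosure to the enol ether; no stereocentre is touched.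

Step 4
Reactants: 4 4-[(1S,2S)-2,6,6-trimethyl-2-(triethylsilyloxy)cyclohexyl]butan-2-one
Product: 5 diethyl 4-[(1S,2S)-2,6,6-trimethyl-2-(triethylsilyloxy)cyclohexyl]but-1-en-2-yl phosphate (terminal enol phosphate)
Conditions: LiN(iPr)2 (1.15 equiv), THF, −78 °C, slow addition of 4, 45 min; ClP(O)(OEt)2 (1.3 equiv), −78 °C → rt; chromatography
Reagents that add atoms: diethyl chlorophosphate, CCOP(=O)(Cl)OCC
Why: Kinetic deprotonation by the hindered amide at −78 °C should take a CH3 proton of the methyl ketone, and O-phosphorylation of the lithium enolate gives the terminal enol phosphate (first half of the Negishi methyl ketone to alkyne conversion), which is freed from any internal isomer at this stage.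

Step 5
Reactants: 5 diethyl 4-[(1S,2S)-2,6,6-trimethyl-2-(triethylsilyloxy)cyclohexyl]but-1-en-2-yl phosphate
Product: 6 {[(1S,2S)-2-(but-3-yn-1-yl)-1,3,3-trimethylcyclohexyl]oxy}triethylsilane (silyl-protected terminal alkyne)
Conditions: LiN(iPr)2 (2.5 equiv), THF, −78 °C → rt, 3 h; H2O quench at 0 °C
Reagents that add atoms: none
Why: Base-induced β-elimination of diethyl phosphate from the 1,1-disubstituted enol phosphate gives the lithium acetylide, which is protonated on quench (second half of the Negishi alkyne synthesis), while the silyl ether and the remote stereocentres are inert to the amide base.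

Step 6
Reactants: 6 {[(1S,2S)-2-(but-3-yn-1-yl)-1,3,3-trimethylcyclohexyl]oxy}triethylsilane
Product: 8 triethyl{[(1S,2S)-2-[(3E)-4-iodo-3-methylbut-3-en-1-yl]-1,3,3-trimethylcyclohexyl]oxy}silane ((E)-vinyl iodide), via alkenyldimethylalane 7 (not isolated)
Conditions: AlMe3 (2.5 equiv), Cp2ZrCl2 (0.25 equiv), CH2Cl2, 0 °C → rt, 16 h; then I2 (1.3 equiv) in THF, −30 → 0 °C; aq. Na2S2O3 and dilute aq. K2CO3 work-up
Reagents that add atoms: trimethylaluminium, C[Al](C)C; iodine, II
Why: Negishi zirconium-catalysed carboalumination adds CH3 and Al syn across the terminal alkyne with Al on the terminal carbon, and iodinolysis of the C–Al bond with retention should give the (E)-2-methyl-1-iodoalkene, the silyl ether being tolerated by AlMe3.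

Step 7
Reactants: 9 (2E,6E)-farnesol
Product: 10 (2E,6E)-farnesal
Conditions: TEMPO (10 mol %), PhI(OAc)2 (1.1 equiv), CH2Cl2, 0 °C → rt; aq. Na2S2O3 wash
Reagents that add atoms: none
Why: Oxoammonium-catalysed (TEMPO) oxidation of a primary allylic alcohol with PhI(OAc)2 as terminal oxidant stops at the aldehyde and should neither isomerise the 2E double bond nor touch the isolated alkenes.

Step 8
Reactants: 10 (2E,6E)-farnesal
Product: 11 (3E,7E)-4,8,12-trimethyltrideca-1,3,7,11-tetraene
Conditions: Ph3PCH3Br (1.3 equiv), KOtBu (1.25 equiv), THF, 0 °C, 30 min; then 10, 0 °C → rt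
Reagents that add atoms: methyltriphenylphosphonium bromide, C[P+](c1ccccc1)(c1ccccc1)c1ccccc1.[Br-]
Why: Wittig methylenation with the non-stabilised ylide converts the enal carbonyl into a terminal vinyl group without disturbing the geometry of the adjacent trisubstituted alkene.

Step 9
Reactants: 11 (3E,7E)-4,8,12-trimethyltrideca-1,3,7,11-tetraene; 8 triethyl{[(1S,2S)-2-[(3E)-4-iodo-3-methylbut-3-en-1-yl]-1,3,3-trimethylcyclohexyl]oxy}silane
Product: 13 triethyl{[(1S,2S)-1,3,3-trimethyl-2-[(3E,7E,11E)-3,8,12,16-tetramethylheptadeca-3,7,11,15-tetraen-1-yl]cyclohexyl]oxy}silane (silyl ether of the target), via homofarnesyl-9-BBN 12 (not isolated)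
Conditions: 11 (1.4 equiv), 9-BBN (1.3 equiv, 0.5 M in THF), 0 °C → rt, 4 h; then 8 (1.0 equiv), PdCl2(dppf) (5 mol %), AsPh3 (5 mol %), Cs2CO3 (3 equiv), DMF/H2O, degassed, rt
Reagents that add atoms: none
Why: Hydroboration with the bulky dialkylborane occurs only at the monosubstituted terminal alkene with boron on the terminal carbon, and the primary B-alkyl-9-BBN then undergoes base-promoted B-alkyl Suzuki-Miyaura coupling with the vinyl iodide (oxidative addition, transmetallation, reductive elimination) with retention of the E geometry.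

Step 10
Reactants: 13 triethyl{[(1S,2S)-1,3,3-trimethyl-2-[(3E,7E,11E)-3,8,12,16-tetramethylheptadeca-3,7,11,15-tetraen-1-yl]cyclohexyl]oxy}silane
Product: 14 (1S,2S)-1,3,3-trimethyl-2-[(3E,7E,11E)-3,8,12,16-tetramethylheptadeca-3,7,11,15-tetraen-1-yl]cyclohexan-1-ol (target CNP0273209.1)
Conditions: Bu4NF (1 M in THF, 3 equiv), THF, rt → 45 °C
Reagents that add atoms: none
Why: Fluoride-induced Si–O cleavage, driven by the strong Si–F bond, frees the tertiary alcohol under non-acidic conditions, so the polyene is not exposed to protons that could start cyclisation or dehydration.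

**Compound list**
1 | (E)-geranylacetone, (5E)-6,10-dimethylundeca-5,9-dien-2-one | CC(C)=CCC/C(C)=C/CCC(C)=O | starting material
2 | (4aS,8aS)-2,5,5,8a-tetramethyl-4a,5,6,7,8,8a-hexahydro-4H-chromene | CC2=CC[C@H]1C(C)(C)CCC[C@]1(C)O2 | intermediate
3 | 4-[(1S,2S)-2-hydroxy-2,6,6-trimethylcyclohexyl]butan-2-one | CC(=O)CC[C@H]1C(C)(C)CCC[C@]1(C)O | intermediate
4 | 4-[(1S,2S)-2,6,6-trimethyl-2-(triethylsilyloxy)cyclohexyl]butan-2-one | CC(=O)CC[C@H]1C(C)(C)CCC[C@]1(C)O[Si](CC)(CC)CC | intermediate
5 | diethyl 4-[(1S,2S)-2,6,6-trimethyl-2-(triethylsilyloxy)cyclohexyl]but-1-en-2-yl phosphate | C=C(OP(=O)(OCC)OCC)CC[C@H]1C(C)(C)CCC[C@]1(C)O[Si](CC)(CC)CC | intermediate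
6 | {[(1S,2S)-2-(but-3-yn-1-yl)-1,3,3-trimethylcyclohexyl]oxy}triethylsilane | C#CCC[C@H]1C(C)(C)CCC[C@]1(C)O[Si](CC)(CC)CC | intermediate
7 | dimethyl[(1E)-2-methyl-4-[(1S,2S)-2,6,6-trimethyl-2-(triethylsilyloxy)cyclohexyl]but-1-en-1-yl]alane | C[Al](C)/C=C(\C)CC[C@H]1C(C)(C)CCC[C@]1(C)O[Si](CC)(CC)CC | intermediate
8 | triethyl{[(1S,2S)-2-[(3E)-4-iodo-3-methylbut-3-en-1-yl]-1,3,3-trimethylcyclohexyl]oxy}silane | I/C=C(\C)CC[C@H]1C(C)(C)CCC[C@]1(C)O[Si](CC)(CC)CC | intermediate
9 | (2E,6E)-farnesol, (2E,6E)-3,7,11-trimethyldodeca-2,6,10-trien-1-ol | CC(C)=CCC/C(C)=C/CC/C(C)=C/CO | starting material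
10 | (2E,6E)-farnesal, (2E,6E)-3,7,11-trimethyldodeca-2,6,10-trienal | CC(C)=CCC/C(C)=C/CC/C(C)=C/C=O | intermediate
11 | (3E,7E)-4,8,12-trimethyltrideca-1,3,7,11-tetraene | CC(C)=CCC/C(C)=C/CC/C(C)=C/C=C | intermediate
12 | 9-[(3E,7E)-4,8,12-trimethyltrideca-3,7,11-trien-1-yl]-9-borabicyclo[3.3.1]nonane (homofarnesyl-9-BBN) | CC(C)=CCC/C(C)=C/CC/C(C)=C/CCB1C2CCCC1CCC2 | intermediate
13 | triethyl{[(1S,2S)-1,3,3-trimethyl-2-[(3E,7E,11E)-3,8,12,16-tetramethylheptadeca-3,7,11,15-tetraen-1-yl]cyclohexyl]oxy}silane | CC(C)=CCC/C(C)=C/CC/C(C)=C/CC/C=C(\C)CC[C@H]1C(C)(C)CCC[C@]1(C)O[Si](CC)(CC)CC | intermediate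
14 | (1S,2S)-1,3,3-trimethyl-2-[(3E,7E,11E)-3,8,12,16-tetramethylheptadeca-3,7,11,15-tetraen-1-yl]cyclohexan-1-ol | CC(C)=CCC/C(C)=C/CC/C(C)=C/CC/C=C(\C)CC[C@H]1C(C)(C)CCC[C@]1(C)O | target

Total step count: 10
Longest linear sequence: 8 steps (steps 1 to 6, then 9 and 10); the farnesol branch (steps 7 and 8) joins at step 9.

**Steps most likely to fail**

Step 1. The C13 substrate may turn over slowly in an active site shaped for a C30 chain. The monocyclic cation may also lose a proton to give ring alkenes before the oxygen captures it, and the oily substrate may transfer poorly into the aqueous phase. The fallback sets out from 1 and gives up enzymatic control of the absolute sense. Protonative cyclisation with FSO3H in 2-nitropropane at −78 °C should give, stereospecifically trans but without enantiocontrol, the racemic trans-fused enol ether F1. Hydrolysis as in step 2 should give the racemic trans hydroxy ketone F2. The enantiomers are then separated by preparative supercritical-fluid chromatography on an amylose tris(3,5-dimethylphenylcarbamate) phase. The (1S,2S) enantiomer is compound 3, where the route is rejoined.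

Step 3. The Lewis-acidic silyl triflate may drive reclosure of the hydroxy ketone to the enol ether, the ketone may be silylated at its enol, and silylation of the hindered tertiary hydroxyl may stay incomplete. The fallback sets out from 3 and removes the ketone before any protection. LiN(iPr)2 (2.2 equiv) at −78 °C forms the alkoxide-enolate dianion, and ClP(O)(OEt)2 (1.05 equiv) should phosphorylate the enolate oxygen in preference to the hindered tertiary alkoxide, giving the hydroxy enol phosphate F3. Excess LiN(iPr)2 then eliminates phosphate to give the hydroxy alkyne F4. With no carbonyl left, silylation with TESOTf and 2,6-lutidine should be uncomplicated and returns to the route at compound 6.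

Step 9. Transmetallation of the homoallylic B-alkyl group to divalent palladium may be slow, which allows protodeboronation, β-hydride elimination from the alkylpalladium species or reduction of the vinyl iodide; over-hydroboration of the trisubstituted alkenes may also erode the borane. The fallback sets out from 8 and 9 and joins the same bond by sulfone alkylation instead of cross-coupling.
- Iodine-lithium exchange on 8 (t-BuLi, Et2O, −78 °C) and trapping with paraformaldehyde should give the (E)-allylic alcohol F5 with retention.
- CBr4 and PPh3 convert it to the allylic bromide F6, and PhSO2Na in DMF gives the allylic phenyl sulfone F7.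
- Farnesol 9 with PBr3 in Et2O at 0 °C gives (2E,6E)-farnesyl bromide F8.
- Deprotonation of F7 with n-BuLi in THF at −78 °C and alkylation with F8 (Biellmann coupling) gives the coupled sulfone F9, as a mixture of epimers at the sulfone carbon.
- Reductive desulfonylation with LiBHEt3 and catalytic PdCl2(dppp) in THF at 0 °C, where hydride is delivered to the less substituted allyl terminus, should return to the route at compound 13.

Further compounds
F1 | step 1 | racemic trans-2,5,5,8a-tetramethyl-4a,5,6,7,8,8a-hexahydro-4H-chromene (both enantiomers) | CC2=CC[C@H]1C(C)(C)CCC[C@]1(C)O2.CC2=CC[C@@H]1C(C)(C)CCC[C@@]1(C)O2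
F2 | step 1 | racemic trans-4-(2-hydroxy-2,6,6-trimethylcyclohexyl)butan-2-one (both enantiomers) | CC(=O)CC[C@H]1C(C)(C)CCC[C@]1(C)O.CC(=O)CC[C@@H]1C(C)(C)CCC[C@@]1(C)O
F3 | step 3 | diethyl 4-[(1S,2S)-2-hydroxy-2,6,6-trimethylcyclohexyl]but-1-en-2-yl phosphate | C=C(OP(=O)(OCC)OCC)CC[C@H]1C(C)(C)CCC[C@]1(C)O
F4 | step 3 | (1S,2S)-2-(but-3-yn-1-yl)-1,3,3-trimethylcyclohexan-1-ol | C#CCC[C@H]1C(C)(C)CCC[C@]1(C)O
F5 | step 9 | (2E)-3-methyl-5-[(1S,2S)-2,6,6-trimethyl-2-(triethylsilyloxy)cyclohexyl]pent-2-en-1-ol | OC/C=C(\C)CC[C@H]1C(C)(C)CCC[C@]1(C)O[Si](CC)(CC)CC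
F6 | step 9 | {[(1S,2S)-2-[(3E)-5-bromo-3-methylpent-3-en-1-yl]-1,3,3-trimethylcyclohexyl]oxy}triethylsilane | BrC/C=C(\C)CC[C@H]1C(C)(C)CCC[C@]1(C)O[Si](CC)(CC)CC
F7 | step 9 | triethyl{[(1S,2S)-1,3,3-trimethyl-2-[(3E)-3-methyl-5-(phenylsulfonyl)pent-3-en-1-yl]cyclohexyl]oxy}silane | O=S(=O)(C/C=C(\C)CC[C@H]1C(C)(C)CCC[C@]1(C)O[Si](CC)(CC)CC)c1ccccc1
F8 | step 9 | (2E,6E)-farnesyl bromide | CC(C)=CCC/C(C)=C/CC/C(C)=C/CBr
F9 | step 9 | triethyl{[(1S,2S)-1,3,3-trimethyl-2-[(3E,7E,11E)-3,8,12,16-tetramethyl-5-(phenylsulfonyl)heptadeca-3,7,11,15-tetraen-1-yl]cyclohexyl]oxy}silane (epimers at the sulfone carbon) | CC(C)=CCC/C(C)=C/CC/C(C)=C/CC(/C=C(\C)CC[C@H]1C(C)(C)CCC[C@]1(C)O[Si](CC)(CC)CC)S(=O)(=O)c1ccccc1
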